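Amounts first: the substrate charged sits as substrate, target, catalyst intermediate B or over-reaction product, and we want the split in this flask.

common to all: free catalyst 1.8 mol%

| run | substrate | partner | added ligand | remark | time |
|---|---|---|---|---|---|
| Friday's | 0.28 M | 1.3 equiv | 50 mM | run made earlier |  |
| Thursday's | 1.1 M | 1.3 equiv | 50 mM | run made earlier |  |
| Monday's | 0.55 M | 1.3 equiv | 100 mM | run made earlier |  |
| flask | 0.55 M | 1.30 equiv | 50 mM |  | 8.0 min |

| run | time / min | target / % | catalyst intermediate B / % | over-reaction product / % | substrate / % |
|---|---|---|---|---|---|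
| Friday's | 0.833 | 6 | 2 | 5 | 93 |
| Friday's | 1.33 | 9 | 0 | 2 | 89 |
| Friday's | 2.00 | 14 | 0 | 7 | 87 |
| Friday's | 2.50 | 15 | 0 | 7 | 76 |
| Friday's | 4.00 | 18 | 1 | 8 | 68 |
| Friday's | 6.00 | 23 | 3 | 21 | 55 |
| Friday's | 10.0 | 20 | 0 | 44 | 36 |
| Thursday's | 0.833 | 22 | 3 | 4 | 76 |
| Thursday's | 1.33 | 28 | 0 | 2 | 68 |
| Thursday's | 2.00 | 39 | 0 | 12 | 53 |
| Thursday's | 2.50 | 41 | 2 | 16 | 44 |
| Thursday's | 4.00 | 45 | 0 | 33 | 24 |
| Thursday's | 6.00 | 36 | 2 | 50 | 12 |
| Thursday's | 10.0 | 18 | 0 | 75 | 2 |
| Monday's | 2.00 | 22 | 0 | 7 | 72 |
| Monday's | 4.00 | 32 | 0 | 19 | 53 |
| Monday's | 6.00 | 32 | 0 | 35 | 34 |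
| Monday's | 8.00 | 27 | 0 | 48 | 21 |
| Monday's | 10.0 | 21 | 0 | 62 | 16 |

(each reading ± 2 percentage points)



1. the species in which most of what was charged as substrate, at 8.0 min sits (substrate / target / catalyst intermediate B / over-reaction product)
2. the largest share itself, whichever of these holds it, in percent of the substrate charged

We build the flask one process at a time. First comes the main step. On Monday's run, substrate down to 16% at 10.0 min gives a first-order decay constant of 0.183 min⁻¹ for [substrate] at this charge.

Next, target is lost. We carry the loss constant of target, the over-reaction product gained per unit of area under the target curve. Monday's readings give 0.244 min⁻¹. We assume it holds unchanged at this flask's ligand.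

Last comes the ligand, since Monday's run had 100 mM and this flask has 50 mM. Friday's and Thursday's runs had this flask's ligand, and this flask's substrate charge lies between theirs on a logarithmic scale. The geometric mean of their decay constants is 0.190 min⁻¹, slightly faster than Monday's, but both are read from scattered readings, and they come from different runs by different routes, so we don't put the gap down to the ligand.

| Our reckoning at the asked time | substrate | target | over-reaction product |
|---|---|---|---|
| main step | 23.1% | 76.9% | none |
| plus loss of target | 23.1% | 26.8% | 50.2% |
| decay read at this flask's ligand | 21.9% | 27.0% | 51.2% |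

With the loss of target, over-reaction product at 50.2% stands above target at 26.8%, and the decay constant read at this flask's ligand moves it by 1 percentage point.

The forecast says over-reaction product at 50%, holding that “ligand has little effect”. Our 51.2% stands slightly above it.

The flask gives over-reaction product at 50.3%, with target at 27.6% and substrate at 22.0%.

    partner + free catalyst → catalyst intermediate A (k = 3.40 L mol⁻¹ s⁻¹)
    substrate + catalyst intermediate A → catalyst intermediate B (k = 0.390 L mol⁻¹ s⁻¹)
    catalyst intermediate B → free catalyst + target (k = 1.00 s⁻¹)
    target → over-reaction product (k = 0.00410 s⁻¹)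
    free catalyst + added ligand ⇌ idle complex, settled at all times (K = 12.0 L mol⁻¹)

With the carried constant, this flask's target is being lost at 0.0673 min⁻¹, as a fraction of the substrate charged, at 8.0 min. It is made at 0.668 of the rate it is used up, so target is falling in this flask by then.

For the flask left until 3.0 min, the same constants give over-reaction product 13.7% and substrate 56.6%. Computed, it holds 12.8% and 58.6%, with substrate the largest share.

All runs were generated by integration with made-up constants, and the scatter is random.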